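**Plan**

- Retrosynthesis: the peroxyhemiacetal (O–C15) is opened to an 11-hydroperoxy 15,16-dialdehyde and the C11–O bond is traced to singlet oxygen on a 16-silyloxy 11,13(16)-diene. Then C12=C13 is cut (Wittig), then ring B at C5–C6 and C7–C8, then C9–C10 (Claisen).
- Forward: ring A is bought as ketoisophorone; the Claisen rearrangement makes C9–C10; ring B is closed by a radical annulation with a two-carbon enol ether; C13–C16 are joined by Wittig olefination; the dioxepine ring forms last.
- Enabling feature: in ring B the CH2–CH(OH) unit C6–C7 lies between C5 (flanked by the fully substituted C4 and C10) and the methylene-bearing C8. An enol ether can therefore be stitched between a C5 radical and a C8≡C17 alkyne, C17 ending as the exocyclic CH2.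
- Helper: a nitro group on C5 makes that radical tertiary and electrophilic; Bu3SnH removes it afterwards and sets 5α-H.
- Stereochemistry: the C2 carbinol (asymmetric transfer hydrogenation) is relayed to C10 (suprafacial Claisen) and C9 (chair, E-alkenyl ether). C7 comes from the chair 6-exo-dig closure, C5 from α-face hydrogen delivery, C11 from face-selective photooxygenation, and C15 is thermodynamic.

Key step: step 9

Atom numbers are those of the labdane skeleton of the target and are used for every intermediate (ring A: C1–C5, C10; ring B: C5–C10; C17 exocyclic methylene; C18–C20 methyls; C11–C16 side chain).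
Assumption: the (S,S)-TsDPEN ruthenium catalyst is taken to give the 4S alcohol 2, by analogy with aryl ketones; the mirror-image ligand would be used if the sense were opposite.
Assumption: compounds 10, 11, 13 and 14 are expected as mixtures of epimers at C5, so their SMILES leave that centre open; it is fixed in step 10. Oxime 9 is an E/Z mixture.

**Step 1**
Reactants: 1 2,6,6-trimethylcyclohex-2-ene-1,4-dione (ketoisophorone)
Product: 2 (4S)-4-hydroxy-2,6,6-trimethylcyclohex-2-en-1-one
Conditions: RuCl(p-cymene)[(S,S)-TsDPEN] (0.5 mol %), HCO2H/Et3N (5:2), CH2Cl2, rt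
Reagents that add atoms: none
Why: Noyori-type asymmetric transfer hydrogenation should reduce only the unhindered carbonyl (the future C2), because the other carbonyl (the future C5) is flanked by the gem-dimethyl carbon and the methyl-bearing alkene carbon, and the chiral ruthenium hydride sets the carbinol centre that later relays its configuration to C10.

**Step 2**
Reactants: 3 4,4-diethoxybut-1-yne
Product: 4 2-[(1E)-4,4-diethoxybut-1-en-1-yl]-4,4,5,5-tetramethyl-1,3,2-dioxaborolane
Conditions: pinacolborane (1.1 equiv), Cp2Zr(H)Cl (5 mol %), Et3N (10 mol %), neat, 60 °C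
Reagents that add atoms: pinacolborane, CC1(C)OBOC1(C)C
Why: Zirconium-catalysed hydroboration of a terminal alkyne is a syn addition that places boron on the terminal carbon and should give the E-alkenyl boronate only.

**Step 3**
Reactants: 2 (4S)-4-hydroxy-2,6,6-trimethylcyclohex-2-en-1-one; 4 2-[(1E)-4,4-diethoxybut-1-en-1-yl]-4,4,5,5-tetramethyl-1,3,2-dioxaborolane
Product: 5 (4S)-4-{[(1E)-4,4-diethoxybut-1-en-1-yl]oxy}-2,6,6-trimethylcyclohex-2-en-1-one
Conditions: Cu(OAc)2 (2 equiv), Et3N (4 equiv), 4 Å molecular sieves, CH2Cl2, air, rt; 2 in threefold excess (recovered)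
Reagents that add atoms: none
Why: Chan–Lam–Evans-type oxidative C–O coupling of an alkenyl boronate with an alcohol runs at room temperature under weakly basic conditions, which the base-sensitive γ-hydroxy enone should tolerate, and it keeps the E geometry of the alkenyl group and the carbinol configuration.

**Step 4**
Reactants: 5 (4S)-4-{[(1E)-4,4-diethoxybut-1-en-1-yl]oxy}-2,6,6-trimethylcyclohex-2-en-1-one
Product: 6 (2R)-4,4-diethoxy-2-[(1R)-1,5,5-trimethyl-6-oxocyclohex-2-en-1-yl]butanal
Conditions: PhMe, 150 °C, sealed tube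
Reagents that add atoms: none
Why: Claisen rearrangement through a chair transition state forms the C9–C10 bond on the ring face that carried the C2–O bond, so the carbinol chirality is transferred to the quaternary C10, while the E-alkenyl ether places the acetal-bearing chain pseudo-equatorial and thereby sets C9; the aldehyde carbon becomes C8 and the alkene moves to C1=C2.

**Step 5**
Reactants: 6 (2R)-4,4-diethoxy-2-[(1R)-1,5,5-trimethyl-6-oxocyclohex-2-en-1-yl]butanal
Product: 7 (2R)-4,4-diethoxy-2-[(1R)-1,3,3-trimethyl-2-oxocyclohexyl]butanal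
Conditions: H2 (1 atm), Pd/C (5 wt %), EtOAc, rt
Reagents that add atoms: none
Why: Heterogeneous hydrogenation should saturate the cis-disubstituted C1=C2 alkene of ring A and leave the aldehyde, the hindered ketone and the acetal alone, which removes an alkene that the later C7 radical could attack in a 5-exo mode.

**Step 6**
Reactants: 7 (2R)-4,4-diethoxy-2-[(1R)-1,3,3-trimethyl-2-oxocyclohexyl]butanal
Product: 8 (2R)-2-[(3S)-5,5-diethoxypent-1-yn-3-yl]-2,6,6-trimethylcyclohexan-1-one
Conditions: dimethyl (1-diazo-2-oxopropyl)phosphonate (1.3 equiv), K2CO3 (2 equiv), MeOH, 0 °C → rt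
Reagents that add atoms: dimethyl (1-diazo-2-oxopropyl)phosphonate (Ohira–Bestmann reagent), CC(=O)C(=[N+]=[N-])P(=O)(OC)OC
Why: Seyferth–Gilbert homologation with the Ohira–Bestmann reagent turns the aldehyde carbon C8 into the internal carbon of a terminal alkyne (C8≡C17) under mild carbonate conditions that should neither epimerise the hindered C9 centre nor touch the non-enolisable ketone.

**Step 7**
Reactants: 8 (2R)-2-[(3S)-5,5-diethoxypent-1-yn-3-yl]-2,6,6-trimethylcyclohexan-1-one
Product: 9 (2R)-2-[(3S)-5,5-diethoxypent-1-yn-3-yl]-2,6,6-trimethylcyclohexan-1-one oxime (E/Z mixture)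
Conditions: NH2OH (50 % in H2O, 10 equiv), EtOH, 90 °C, sealed tube, prolonged heating
Reagents that add atoms: hydroxylamine, NO
Why: Oxime condensation at C5 is slow because the ketone is flanked by two quaternary carbons, so free hydroxylamine in large excess and prolonged heating are used, in line with the behaviour of fenchone-type ketones; the alkyne and the acetal are inert to these conditions.

**Step 8**
Reactants: 9 (2R)-2-[(3S)-5,5-diethoxypent-1-yn-3-yl]-2,6,6-trimethylcyclohexan-1-one oxime
Product: 11 (3R)-2-chloro-3-[(3S)-5,5-diethoxypent-1-yn-3-yl]-1,1,3-trimethyl-2-nitrocyclohexane (C2 epimers; ring C2 is labdane C5), via chloronitroso compound 10 (not isolated)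
Conditions: NaOCl (aq, 4 equiv), n-Bu4NHSO4 (10 mol %), pH 5.5 buffer, CH2Cl2, 0 °C → rt
Reagents that add atoms: sodium hypochlorite, [Na+].[O-]Cl
Why: Hypochlorous acid chlorinates the oxime carbon to the geminal chloronitroso compound and a second equivalent oxidises nitrogen, a known one-flask route from ketoximes to geminal chloronitro compounds that brings the radical leaving group (Cl) and the removable activating group (NO2) onto C5 together.

**Step 9**
Reactants: 11 (3R)-2-chloro-3-[(3S)-5,5-diethoxypent-1-yn-3-yl]-1,1,3-trimethyl-2-nitrocyclohexane; 12 trimethyl(vinyloxy)silane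
Product: 14 12,12-diethoxy-5-nitro-13,14,15,16-tetranorlabd-8(17)-en-7β-ol (C5 epimers), via trimethylsilyl ether 13 (not isolated)
Conditions: 12 (30 equiv) as co-solvent, PhH, 80 °C; 11 and Bu3SnH (1.3 equiv) with AIBN (0.2 equiv) added together by syringe pump over 10 h; then K2CO3, MeOH, rt
Reagents that add atoms: none
Why: Proposed new method: the Bu3Sn radical removes chlorine from the geminal chloronitro carbon C5 (electron transfer to the nitro group, loss of chloride), the electrophilic tertiary α-nitro radical adds to the unsubstituted terminus of the electron-rich enol ether 12 (C5–C6), and the nucleophilic α-silyloxy radical at C7 closes ring B on the internal alkyne carbon C8 in the 6-exo-dig mode (C7–C8), the vinyl radical at C17 then taking hydrogen from Bu3SnH; the closest known reaction types are tin hydride cyclisations of α-halo nitroalkanes onto alkenes, additions of α-nitroalkyl radicals to silyl enol ethers, and Giese addition/exo-dig cyclisation annulations. A radical is used because C5 lies between the fully substituted C4 and C10, where an early transition state tolerates the congestion, and the alternation of radical polarity (electrophilic at C5, nucleophilic at C7) matches each radical with its acceptor. C7 is set in a chair-like transition state of ring B in which the OSiMe3 group and the C9 side chain are both pseudo-equatorial (cis-1,3), which should give 7β-O whichever face of C5 was attacked. C5 is formed as a mixture, which does not matter because step 10 planarises it. The step needs bimolecular addition to outrun hydrogen transfer to the C5 radical and electron transfer from the C7 radical to unreacted 11; the large excess of 12 and the slow joint addition of 11 and Bu3SnH are meant to secure this, while in the substrate ring A is saturated, the side chain carries no π bond, the alkyne is terminal (exo closure), and direct attack of the C5 radical on the alkyne would be 4-exo or 5-endo.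

**Step 10**
Reactants: 14 12,12-diethoxy-5-nitro-13,14,15,16-tetranorlabd-8(17)-en-7β-ol
Product: 15 12,12-diethoxy-13,14,15,16-tetranorlabd-8(17)-en-7β-ol (5α-H, 9α-H, 10β-CH3)
Conditions: Bu3SnH (3 equiv), AIBN (0.5 equiv, in portions), PhMe, 110 °C
Reagents that add atoms: none
Why: Radical denitration of a tertiary nitro compound with Bu3SnH gives the C5 radical inside the finished decalin, and hydrogen should be delivered to its α face because the β face is covered by the two axial methyl groups on C4 and C10, which sets the trans ring fusion (5α-H) from either C5 epimer.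

**Step 11**
Reactants: 15 12,12-diethoxy-13,14,15,16-tetranorlabd-8(17)-en-7β-ol
Product: 16 7β-hydroxy-13,14,15,16-tetranorlabd-8(17)-en-12-al
Conditions: p-TsOH·H2O (10 mol %), acetone/H2O (10:1), rt
Reagents that add atoms: water, O
Why: Acid-catalysed acetal hydrolysis frees the C12 aldehyde under conditions mild enough for the secondary allylic alcohol and the exocyclic alkene.

**Step 12**
Reactants: 17 [2-(1,3-dioxolan-2-yl)ethyl]triphenylphosphonium bromide
Product: 19 3-(1,3-dioxolan-2-yl)-2-(triphenylphosphoranylidene)propanal, via phosphorus ylide 18 (not isolated)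
Conditions: KOt-Bu (2.1 equiv), THF, 0 °C; then HCO2Et (1.2 equiv), 0 °C → rt
Reagents that add atoms: ethyl formate, CCOC=O
Why: Deprotonation of the phosphonium salt and C-formylation of the resulting ylide with ethyl formate is the standard route to α-formyl-stabilised ylides, the second equivalent of base regenerating the ylide from the acylated phosphonium ion.

**Step 13**
Reactants: 16 7β-hydroxy-13,14,15,16-tetranorlabd-8(17)-en-12-al; 19 3-(1,3-dioxolan-2-yl)-2-(triphenylphosphoranylidene)propanal
Product: 20 (12E)-15,15-(ethylenedioxy)-7β-hydroxylabda-8(17),12-dien-16-al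
Conditions: PhMe, 90 °C
Reagents that add atoms: none
Why: Wittig reaction of a formyl-stabilised ylide with an unhindered aldehyde is E-selective, so C11 ends trans to the formyl carbon C16 and cis to C14, as the dioxepine ring requires, and the free hydroxyl group and the acetal are not affected.

**Step 14**
Reactants: 20 (12E)-15,15-(ethylenedioxy)-7β-hydroxylabda-8(17),12-dien-16-al
Product: 21 (11E,13(16)E)-15,15-(ethylenedioxy)-7β,16-bis(triethylsilyloxy)labda-8(17),11,13(16)-triene
Conditions: Et3SiCl (2.6 equiv), THF, −78 °C; KN(SiMe3)2 (2.3 equiv) added slowly; → −20 °C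
Reagents that add atoms: chlorotriethylsilane, CC[Si](Cl)(CC)CC
Why: The amide base removes the hydroxyl proton and then the γ-proton at C11 of the enal (vinylogous enolisation), and O-silylation of the dienolate gives the 1-silyloxy diene, the C14 protons not being conjugated to the carbonyl group and the acetal being stable to base.

**Step 15**
Reactants: 21 (11E,13(16)E)-15,15-(ethylenedioxy)-7β,16-bis(triethylsilyloxy)labda-8(17),11,13(16)-triene
Product: 24 (11S,15R)-11,15-epidioxy-7β,15-dihydroxylabda-8(17),12-dien-16-al (CNP0269954.2), via hydroperoxy enal 22 (not isolated), via hydroperoxy dialdehyde 23 (not isolated)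
Conditions: O2, tetraphenylporphyrin (1 mol %), visible light, CH2Cl2/MeOH (9:1), −78 °C; then 1 M HCl (aq), THF, 0 °C → rt
Reagents that add atoms: oxygen, O=O; water, O
Why: Singlet oxygen attacks the electron-rich diene at its remote terminus C11, as in the known photooxygenation of dienol ethers to γ-hydroperoxy enones, from the face turned away from C10 (C20 methyl and C1 methylene) in the conformer with H9 eclipsing the diene, the s-trans diene giving the 12E enal; aqueous acid then removes both silyl groups and the dioxolane, and the hydroperoxide adds to the C15 aldehyde to give the seven-membered peroxyhemiacetal with C15 under thermodynamic (anomeric) control.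

**Compound list**

1 | 2,6,6-trimethylcyclohex-2-ene-1,4-dione (ketoisophorone) | CC1=CC(=O)CC(C)(C)C1=O | starting material
2 | (4S)-4-hydroxy-2,6,6-trimethylcyclohex-2-en-1-one | CC1=C[C@@H](O)CC(C)(C)C1=O | intermediate
3 | 4,4-diethoxybut-1-yne | C#CCC(OCC)OCC | starting material
4 | 2-[(1E)-4,4-diethoxybut-1-en-1-yl]-4,4,5,5-tetramethyl-1,3,2-dioxaborolane | CCOC(C/C=C/B1OC(C)(C)C(C)(C)O1)OCC | intermediate
5 | (4S)-4-{[(1E)-4,4-diethoxybut-1-en-1-yl]oxy}-2,6,6-trimethylcyclohex-2-en-1-one | CC1=C[C@@H](O/C=C/CC(OCC)OCC)CC(C)(C)C1=O | intermediate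
6 | (2R)-4,4-diethoxy-2-[(1R)-1,5,5-trimethyl-6-oxocyclohex-2-en-1-yl]butanal | O=C[C@H](CC(OCC)OCC)[C@@]1(C)C=CCC(C)(C)C1=O | intermediate
7 | (2R)-4,4-diethoxy-2-[(1R)-1,3,3-trimethyl-2-oxocyclohexyl]butanal | O=C[C@H](CC(OCC)OCC)[C@@]1(C)CCCC(C)(C)C1=O | intermediate
8 | (2R)-2-[(3S)-5,5-diethoxypent-1-yn-3-yl]-2,6,6-trimethylcyclohexan-1-one | C#C[C@H](CC(OCC)OCC)[C@@]1(C)CCCC(C)(C)C1=O | intermediate
9 | (2R)-2-[(3S)-5,5-diethoxypent-1-yn-3-yl]-2,6,6-trimethylcyclohexan-1-one oxime (E/Z) | C#C[C@H](CC(OCC)OCC)[C@@]1(C)CCCC(C)(C)C1=NO | intermediate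
10 | (3R)-2-chloro-3-[(3S)-5,5-diethoxypent-1-yn-3-yl]-1,1,3-trimethyl-2-nitrosocyclohexane (C2 epimers) | C#C[C@H](CC(OCC)OCC)[C@@]1(C)CCCC(C)(C)C1(Cl)N=O | intermediate
11 | (3R)-2-chloro-3-[(3S)-5,5-diethoxypent-1-yn-3-yl]-1,1,3-trimethyl-2-nitrocyclohexane (C2 epimers) | C#C[C@H](CC(OCC)OCC)[C@@]1(C)CCCC(C)(C)C1(Cl)[N+](=O)[O-] | intermediate
12 | trimethyl(vinyloxy)silane | C=CO[Si](C)(C)C | starting material
13 | 12,12-diethoxy-5-nitro-7β-(trimethylsilyloxy)-13,14,15,16-tetranorlabd-8(17)-ene (C5 epimers) | C=C1[C@H](CC(OCC)OCC)[C@@]2(C)CCCC(C)(C)C2([N+](=O)[O-])C[C@@H]1O[Si](C)(C)C | intermediate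
14 | 12,12-diethoxy-5-nitro-13,14,15,16-tetranorlabd-8(17)-en-7β-ol (C5 epimers) | C=C1[C@H](CC(OCC)OCC)[C@@]2(C)CCCC(C)(C)C2([N+](=O)[O-])C[C@@H]1O | intermediate
15 | 12,12-diethoxy-13,14,15,16-tetranorlabd-8(17)-en-7β-ol | C=C1[C@H](CC(OCC)OCC)[C@@]2(C)CCCC(C)(C)[C@@H]2C[C@@H]1O | intermediate
16 | 7β-hydroxy-13,14,15,16-tetranorlabd-8(17)-en-12-al | C=C1[C@H](CC=O)[C@@]2(C)CCCC(C)(C)[C@@H]2C[C@@H]1O | intermediate
17 | [2-(1,3-dioxolan-2-yl)ethyl]triphenylphosphonium bromide | [Br-].C1COC(CC[P+](c2ccccc2)(c2ccccc2)c2ccccc2)O1 | starting material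
18 | [2-(1,3-dioxolan-2-yl)ethylidene]triphenylphosphorane | C1COC(CC=P(c2ccccc2)(c2ccccc2)c2ccccc2)O1 | intermediate
19 | 3-(1,3-dioxolan-2-yl)-2-(triphenylphosphoranylidene)propanal | O=CC(CC1OCCO1)=P(c1ccccc1)(c1ccccc1)c1ccccc1 | intermediate
20 | (12E)-15,15-(ethylenedioxy)-7β-hydroxylabda-8(17),12-dien-16-al | C=C1[C@H](C/C=C(/C=O)CC3OCCO3)[C@@]2(C)CCCC(C)(C)[C@@H]2C[C@@H]1O | intermediate
21 | (11E,13(16)E)-15,15-(ethylenedioxy)-7β,16-bis(triethylsilyloxy)labda-8(17),11,13(16)-triene | C=C1[C@H](/C=C/C(CC3OCCO3)=C/O[Si](CC)(CC)CC)[C@@]2(C)CCCC(C)(C)[C@@H]2C[C@@H]1O[Si](CC)(CC)CC | intermediate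
22 | (11S,12E)-15,15-(ethylenedioxy)-11-hydroperoxy-7β-(triethylsilyloxy)labda-8(17),12-dien-16-al | C=C1[C@H]([C@@H](OO)/C=C(/C=O)CC3OCCO3)[C@@]2(C)CCCC(C)(C)[C@@H]2C[C@@H]1O[Si](CC)(CC)CC | intermediate
23 | (11S,12E)-11-hydroperoxy-7β-hydroxylabda-8(17),12-diene-15,16-dial | C=C1[C@H]([C@@H](OO)/C=C(/C=O)CC=O)[C@@]2(C)CCCC(C)(C)[C@@H]2C[C@@H]1O | intermediate
24 | (11S,15R)-11,15-epidioxy-7β,15-dihydroxylabda-8(17),12-dien-16-al (CNP0269954.2) | C=C1[C@H]([C@@H]2C=C(C=O)C[C@H](O)OO2)[C@@]2(C)CCCC(C)(C)[C@@H]2C[C@@H]1O | target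

**Step count**

Total steps: 15. Longest linear sequence: 13 (steps 1, 3 to 11, 13 to 15).

**Steps most likely to fail**

Step 9 (proposed new method). Three processes may defeat the annulation: hydrogen transfer to the hindered C5 radical before it adds to 12; electron transfer from the C7 radical to unreacted 11, which ends the sequence at the aldehyde stage; and a 1,5-hydrogen shift from the propargylic C9–H to the C7 radical. The fallback separates the two bond formations and uses known reaction types. It sets out from 11: Keck radical allylation with allyltributylstannane (AIBN, PhH, 80 °C) should give (3R)-2-allyl-3-[(3S)-5,5-diethoxypent-1-yn-3-yl]-1,1,3-trimethyl-2-nitrocyclohexane F1. Lemieux–Johnson cleavage of the terminal alkene (OsO4 cat., NaIO4, 2,6-lutidine, dioxane/H2O), which the alkyne should survive, gives 2-[(6R)-6-[(3S)-5,5-diethoxypent-1-yn-3-yl]-2,2,6-trimethyl-1-nitrocyclohexyl]acetaldehyde F2. Nickel-catalysed reductive alkyne–aldehyde cyclisation (Ni(cod)2, an N-heterocyclic carbene ligand, Et3SiH, THF) then closes ring B at C7–C8 to 12,12-diethoxy-5-nitro-7β-(triethylsilyloxy)-13,14,15,16-tetranorlabd-8(17)-ene F3, and Bu4NF in THF returns to the route at 14.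

Step 15. Facial selectivity at C11 may be poor, oxygen may attack C13 or add across the diene, and the allylic hydroperoxide may fragment in acid (Hock cleavage). The fallback puts the oxygen on C11 under catalyst control before the alkene is made. It sets out from 16: proline-catalysed α-oxygenation of the aldehyde with singlet oxygen (O2, tetraphenylporphyrin, light, the proline enantiomer that gives the configuration shown, DMF, 0 °C) gives (11R)-11-hydroperoxy-7β-hydroxy-13,14,15,16-tetranorlabd-8(17)-en-12-al F4 (11R by the sequence rule, same spatial arrangement as C11 of 24). 2-Methoxypropene with pyridinium p-toluenesulfonate masks the hydroperoxide and the alcohol as (11R)-7β-(2-methoxypropan-2-yloxy)-11-(2-methoxypropan-2-ylperoxy)-13,14,15,16-tetranorlabd-8(17)-en-12-al F5. Wittig reaction with 19 gives (11S,12E)-15,15-(ethylenedioxy)-7β-(2-methoxypropan-2-yloxy)-11-(2-methoxypropan-2-ylperoxy)labda-8(17),12-dien-16-al F6, and 1 M HCl in THF removes all three protecting groups and closes the ring, returning at 24.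

Step 7. Condensation at the C5 ketone may stall because both neighbours are quaternary. The fallback makes the C=N bond while C10 is still trigonal and lets the rearrangement build the congestion. It sets out from 5: hydroxylamine in pyridine/EtOH gives (4S)-4-{[(1E)-4,4-diethoxybut-1-en-1-yl]oxy}-2,6,6-trimethylcyclohex-2-en-1-one oxime F7, and t-BuMe2SiCl with imidazole gives its O-(tert-butyldimethylsilyl) oxime F8. Claisen rearrangement (PhMe, 150 °C) gives (2R)-2-[(1R)-6-{[tert-butyl(dimethyl)silyl]oxyimino}-1,5,5-trimethylcyclohex-2-en-1-yl]-4,4-diethoxybutanal F9, and hydrogenation (H2, Pd/C) gives (2R)-2-[(1R)-2-{[tert-butyl(dimethyl)silyl]oxyimino}-1,3,3-trimethylcyclohexyl]-4,4-diethoxybutanal F10. The Ohira–Bestmann reaction in K2CO3/MeOH, with methanolysis of the O-silyl oxime, returns at 9.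

**Further compounds**

F1 | step 9 | (3R)-2-allyl-3-[(3S)-5,5-diethoxypent-1-yn-3-yl]-1,1,3-trimethyl-2-nitrocyclohexane (C2 epimers) | C#C[C@H](CC(OCC)OCC)[C@@]1(C)CCCC(C)(C)C1(CC=C)[N+](=O)[O-]
F2 | step 9 | 2-[(6R)-6-[(3S)-5,5-diethoxypent-1-yn-3-yl]-2,2,6-trimethyl-1-nitrocyclohexyl]acetaldehyde (C1 epimers) | C#C[C@H](CC(OCC)OCC)[C@@]1(C)CCCC(C)(C)C1(CC=O)[N+](=O)[O-]
F3 | step 9 | 12,12-diethoxy-5-nitro-7β-(triethylsilyloxy)-13,14,15,16-tetranorlabd-8(17)-ene (C5 epimers) | C=C1[C@H](CC(OCC)OCC)[C@@]2(C)CCCC(C)(C)C2([N+](=O)[O-])C[C@@H]1O[Si](CC)(CC)CC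
F4 | step 15 | (11R)-11-hydroperoxy-7β-hydroxy-13,14,15,16-tetranorlabd-8(17)-en-12-al | C=C1[C@H]([C@@H](OO)C=O)[C@@]2(C)CCCC(C)(C)[C@@H]2C[C@@H]1O
F5 | step 15 | (11R)-7β-(2-methoxypropan-2-yloxy)-11-(2-methoxypropan-2-ylperoxy)-13,14,15,16-tetranorlabd-8(17)-en-12-al | C=C1[C@H]([C@@H](OOC(C)(C)OC)C=O)[C@@]2(C)CCCC(C)(C)[C@@H]2C[C@@H]1OC(C)(C)OC
F6 | step 15 | (11S,12E)-15,15-(ethylenedioxy)-7β-(2-methoxypropan-2-yloxy)-11-(2-methoxypropan-2-ylperoxy)labda-8(17),12-dien-16-al | C=C1[C@H]([C@@H](OOC(C)(C)OC)/C=C(/C=O)CC3OCCO3)[C@@]2(C)CCCC(C)(C)[C@@H]2C[C@@H]1OC(C)(C)OC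
F7 | step 7 | (4S)-4-{[(1E)-4,4-diethoxybut-1-en-1-yl]oxy}-2,6,6-trimethylcyclohex-2-en-1-one oxime | CC1=C[C@@H](O/C=C/CC(OCC)OCC)CC(C)(C)C1=NO
F8 | step 7 | (4S)-4-{[(1E)-4,4-diethoxybut-1-en-1-yl]oxy}-2,6,6-trimethylcyclohex-2-en-1-one O-(tert-butyldimethylsilyl) oxime | CC1=C[C@@H](O/C=C/CC(OCC)OCC)CC(C)(C)C1=NO[Si](C)(C)C(C)(C)C
F9 | step 7 | (2R)-2-[(1R)-6-{[tert-butyl(dimethyl)silyl]oxyimino}-1,5,5-trimethylcyclohex-2-en-1-yl]-4,4-diethoxybutanal | O=C[C@H](CC(OCC)OCC)[C@@]1(C)C=CCC(C)(C)C1=NO[Si](C)(C)C(C)(C)C
F10 | step 7 | (2R)-2-[(1R)-2-{[tert-butyl(dimethyl)silyl]oxyimino}-1,3,3-trimethylcyclohexyl]-4,4-diethoxybutanal | O=C[C@H](CC(OCC)OCC)[C@@]1(C)CCCC(C)(C)C1=NO[Si](C)(C)C(C)(C)C
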